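The runs come from a simulation from invented constants, noise included.

Late in Thursday's run the side product flattens, and that is where the dispute over these flasks begins.

| setting | Wednesday's | Thursday's | Saturday's | Monday's | east | north | north-west | south |
|---|---|---|---|---|---|---|---|---|
| starting complex | 0.094 M | 0.094 M | 0.094 M | 0.14 M | 0.094 M (fed, over 10 min) | 0.094 M | 0.094 M | 0.094 M |
| incoming ligand | 0.0658 M | 0.033 M | 0.049 M | 0.0658 M | 0.0658 M | 0.0658 M (in portions, 2, over 10 min) | 0.0658 M (fed, over 10 min) | 0.0658 M |
| remark | run made earlier | run made earlier | run made earlier | run made earlier | all else is in the flask from the start; the feed brings no volume worth counting | first portion at the start, last at 10 min | all else is in the flask from the start; the feed brings no volume worth counting | everything together at the start |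
| time |  |  |  |  | 15 min | 15 min | 15 min | 15 min |

| run | time / min | side product / % | complex with four exchanged / % |
|---|---|---|---|
| Wednesday's | 0.667 | 1.6 | 0.9 |
| Wednesday's | 1.33 | 5.4 | 0 |
| Wednesday's | 2.50 | 11.0 | 0 |
| Wednesday's | 5.00 | 24.3 | 0 |
| Wednesday's | 10.0 | 46.1 | 1.8 |
| Thursday's | 1.00 | 1.4 | 0.7 |
| Thursday's | 3.00 | 9.5 | 1.1 |
| Thursday's | 6.00 | 18.3 | 0 |
| Thursday's | 8.00 | 23.7 | 0.9 |
| Thursday's | 12.0 | 27.8 | 0 |
| Saturday's | 1.00 | 1.8 | 0 |
| Saturday's | 3.00 | 10.4 | 0 |
| Saturday's | 6.00 | 23.2 | 0.9 |
| Saturday's | 8.00 | 31.9 | 1.5 |
| Saturday's | 12.0 | 39.0 | 0 |
| Monday's | 2.50 | 10.7 | 0 |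
| Monday's | 5.00 | 22.0 | 0.9 |
| Monday's | 8.00 | 31.7 | 1.1 |
| Monday's | 10.0 | 37.3 | 0.4 |
| Monday's | 12.0 | 41.6 | 0.2 |

(scatter of a reading: 1 percentage point)



1. the flask that comes out highest in amount of side product, in percent of the starting complex charged; "all alike" if 1.5 percentage points covers them all (east / north / north-west / south / all alike)
2. amount of side product at the end, in percent of the starting complex charged, east
3. amount of side product at the end, in percent of the starting complex charged, north
4. amount of side product at the end, in percent of the starting complex charged, north-west
5. amount of side product at the end, in percent of the starting complex charged, south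

The first chemist reads the ends of the runs. She takes one incoming ligand per side product, with incoming ligand as the limiting reagent, and so defines the ligand ceiling, c(incoming ligand)/c(starting complex) as charged: 70.0% for each of the four flasks. Thursday's run has a ceiling of 35.1% and stands at 27.8% at its last reading, and Saturday's has 52.1% and stands at 39.0%. The charges match, so she expects the flasks within 1.5 percentage points of one another.

The second chemist replaces the curve by its mean. Wednesday's run made 46.1% in 10.0 min, and that straight line gives south 69.2% at 15 min. A feed or a pair of portions delivers its charge on average 5.00 min late, so the same line gives the other three flasks 46.1%, a gap far wider than the margin. The line may run high for south, though: Thursday's run gained 4.1 points from 8.00 min to 12.0 min.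

The forecast's numbers land on the second chemist's side, with south highest: “South simply continues Wednesday's run”, to 56%, against 41% for east, 45% for north and 47% for north-west. Its south lies below the line, and its other flasks spread around 46.1%.

South comes out highest at 54.9%, with east at 42.6%, north at 41.9% and north-west at 44.8%.

    starting complex + incoming ligand ⇌ leaving ligand + complex with one exchanged (K = 5.60, k = 0.0570 M⁻¹ s⁻¹)
    complex with one exchanged + incoming ligand ⇌ leaving ligand + complex with two exchanged (K = 0.490, k = 0.130 M⁻¹ s⁻¹)
    complex with two exchanged + incoming ligand ⇌ leaving ligand + complex with three exchanged (K = 15.0, k = 0.0320 M⁻¹ s⁻¹)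
    complex with three exchanged + incoming ligand ⇌ leaving ligand + complex with four exchanged (K = 1.10, k = 0.0810 M⁻¹ s⁻¹)
    complex with four exchanged + incoming ligand → over-reaction product (k = 0.0280 M⁻¹ s⁻¹)
    complex with one exchanged → side product (k = 0.00670 s⁻¹)

The forecast held, and the ceiling belongs to later times: at 150 min south has 68.2% and north 69.1%, within the margin of each other and just under 70.0%. A neighbour like north, with 0.38 M of starting complex, has a ceiling of 17.3%. At 15.0 min that neighbour holds 15.1% side product and 1.91% complex with one exchanged, with 0.982% of its incoming ligand left.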